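**Plan**

1. Retrosynthesis: remove the acetates, the angelate and the epoxide (leaving the C8=C9 alkene and the C10 allylic alcohol). Then cut C5–C6 while reconnecting C6–C10, which turns ring B (C1–C5–C6–C7–C8–C9–C10) into a cyclopentane-1,3-dione (C6–C10) attached through C10 to C1 of ring A. The dione is cut at C6–C10 (Dieckmann) and C9=C10 (Wittig), and ring A at C1–C5 (ring contraction of a cyclohexene oxide).
2. Forward: (S)-carvone → ring A as an α-quaternary cyclopentanecarbaldehyde (the formyl carbon is C10) → dione ring built on C10 → photochemical two-carbon ring enlargement to ring B → C14 methyl and C8=C9, angelate, epoxide, acetates.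
3. Enabling feature: in the dione, the C5–H of ring A is γ to the C6 carbonyl (C6–C10–C1–C5) and cis to C10, so the excited C6=O can take this hydrogen and bond to C5. The cyclobutanol C1–C5–C6–C10 is a β-hydroxy ketone towards C9=O and opens at C6–C10 to give ring B.
4. Stereochemistry: the single stereocentre of carvone sets C2 (Luche reduction), the epoxide (OH-directed) and C1 (stereospecific 1,2-shift). C1 and C2 then set C4 (allylic oxidation from the open β-face). C4 sets C5 (equilibration) and C6 (OH-directed hydride). A C2/C10 silylene ring fixes C10, and the C10 hydroxyl directs the epoxide (C8, C9).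

Key step: step 12

Remark: daucane numbering is used for all skeleton carbons (C1 = quaternary ring-fusion carbon with the methyl group; C2–C4 in ring A; C5 = ring-fusion CH; C6–C10 in ring B). α is the face of H-5 in the target, β that of the C1 methyl group. Compounds 1, 8 and 19 are taken as commercially available.

**Route**

Step 1
Reactants: 1 (S)-(+)-carvone
Product: 2 (1S,5S)-cis-carveol
Conditions: NaBH4, CeCl3·7H2O, MeOH, −78 to 0 °C
Reagents that add atoms: none
Why: Luche 1,2-reduction of the enone; hydride adds axially to the half-chair that keeps isopropenyl equatorial, so the new carbinol centre (later C2) has OH cis to isopropenyl.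

Step 2
Reactants: 2 (1S,5S)-cis-carveol
Product: 3 (1S,2S,4R,6R)-1-methyl-4-(prop-1-en-2-yl)-7-oxabicyclo[4.1.0]heptan-2-ol (OH, epoxide O and isopropenyl on one face)
Conditions: VO(acac)2 (2 mol %), t-BuOOH, CH2Cl2, 0 °C to rt
Reagents that add atoms: tert-butyl hydroperoxide, CC(C)(C)OO
Why: Hydroxyl-directed epoxidation of the allylic alcohol through a vanadate ester delivers oxygen syn to OH, which sets both epoxide carbons, and leaves the isopropenyl group alone.

Step 3
Reactants: 3 all-cis epoxy alcohol
Product: 4 (1R,2S,4S,6R)-1-methyl-4-(prop-1-en-2-yl)-7-oxabicyclo[4.1.0]heptan-2-yl acetate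
Conditions: Ac2O, pyridine, DMAP (cat.), CH2Cl2, 0 °C to rt
Reagents that add atoms: acetic anhydride, CC(=O)OC(C)=O
Why: Acylation of the secondary alcohol; the acetate is syn to the epoxide and cannot participate, and it makes the carbinol carbon a poor hydride donor in step 4.

Step 4
Reactants: 4 epoxy acetate
Product: 5 (1S,2R,4S)-2-formyl-2-methyl-4-(prop-1-en-2-yl)cyclopentyl acetate (formyl, acetoxy and isopropenyl cis; methyl trans)
Conditions: MeAl(OC6H2-2,6-tBu2-4-Br)2 (MABR, 2.2 equiv), CH2Cl2, −78 to −20 °C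
Reagents that add atoms: none
Why: Lewis-acid epoxide-to-aldehyde (Meinwald, semipinacol) rearrangement of a trisubstituted cyclohexene oxide: the epoxide opens at its tertiary carbon and the ring carbon on the neighbouring epoxide carbon shifts anti to the leaving oxygen, which contracts the ring and forms the quaternary centre (later C1) with inversion, so formyl ends cis to acetoxy and isopropenyl; the epoxide oxygen cis to isopropenyl (as in trans-limonene oxide) is the arrangement that favours ring contraction over hydride shift.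

Step 5
Reactants: 5 ring-contracted aldehyde
Product: 6 (1S,2R,4R)-2-formyl-4-hydroxy-2-methyl-4-(prop-1-en-2-yl)cyclopentyl acetate
Conditions: SeO2 (30 mol %), t-BuOOH (3 equiv), CH2Cl2, 0 °C to rt
Reagents that add atoms: tert-butyl hydroperoxide, CC(C)(C)OO
Why: Allylic oxidation with SeO2 (ene reaction, then [2,3]-sigmatropic shift of the allylseleninic acid): in a 1,1-disubstituted alkene the ring methine is the preferred allylic site, C4 is planar in the intermediate, and oxygen should be delivered to the face opposite the cis formyl and acetoxy groups, so OH replaces H with overall retention.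

Step 6
Reactants: 6 tertiary allylic alcohol
Product: 7 (1S,2R,4R)-2-formyl-4-hydroxy-2-methyl-4-(propan-2-yl)cyclopentyl acetate
Conditions: H2 (1 atm), [Ir(cod)(PCy3)(py)]PF6 (5 mol %), CH2Cl2, rt
Reagents that add atoms: none
Why: Hydroxyl-directed homogeneous hydrogenation of the 1,1-disubstituted alkene with a cationic iridium catalyst, which should neither hydrogenolyse the tertiary allylic C–O bond nor reduce the hindered aldehyde; no stereocentre is formed.

Step 7
Reactants: 7 hydroxy aldehyde; 8 (4-ethoxy-4-oxobutyl)triphenylphosphonium bromide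
Product: 9 ethyl (4Z)-5-[2α-acetoxy-4β-hydroxy-1β-methyl-4α-(propan-2-yl)cyclopent-1α-yl]pent-4-enoate
Conditions: 8 (2.4 equiv), NaN(SiMe3)2 (2.3 equiv), THF, −78 to 0 °C; then 7, −78 °C to rt
Reagents that add atoms: none
Why: Wittig olefination of the non-enolisable α-quaternary aldehyde with a non-stabilised ylide gives the (Z)-alkene (the geometry is lost in step 8); one equivalent of ylide is spent on the tertiary hydroxyl.

Step 8
Reactants: 9 (Z)-alkenoate
Product: 11 ethyl 4-oxo-5-[2α-acetoxy-4β-hydroxy-1β-methyl-4α-(propan-2-yl)cyclopent-1α-yl]pentanoate, via B-alkyl-9-borabicyclononane 10 (not isolated)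
Conditions: 9-BBN (2.5 equiv), THF, 0 °C to rt; then [C5H5NH][CrO3Cl] (6 equiv), CH2Cl2, 40 °C
Reagents that add atoms: pyridinium chlorochromate, [O-][Cr](=O)(=O)Cl.c1cc[nH+]cc1
Why: Hydroboration–oxidation: 9-BBN puts boron on the alkene carbon remote from the quaternary C1 (this carbon becomes C9), and oxidation of the secondary alkylborane with pyridinium chlorochromate gives the ketone directly, which avoids the γ-hydroxy ester and its lactonisation.

Step 9
Reactants: 11 γ-keto ester
Product: 12 2-[2α,4β-dihydroxy-1β-methyl-4α-(propan-2-yl)cyclopent-1α-yl]cyclopentane-1,3-dione (largely enolised)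
Conditions: NaOEt (3.5 equiv), EtOH, 78 °C; then 1 M HCl
Reagents that add atoms: none
Why: Dieckmann (intramolecular Claisen) condensation: only the C10 carbanion can close a five-membered ring and the product is drawn to completion as its enolate; ethoxide also removes the C2 acetate by transesterification, which frees the hydroxyl needed in step 11.

Step 10
Reactants: 12 2-substituted 1,3-dione
Product: 13 2-hydroxy-2-[2α,4β-dihydroxy-1β-methyl-4α-(propan-2-yl)cyclopent-1α-yl]cyclopentane-1,3-dione
Conditions: dimethyldioxirane (1.1 equiv), acetone, 0 °C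
Reagents that add atoms: dimethyldioxirane, CC1(C)OO1
Why: Electrophilic hydroxylation of the dione enol makes C10 quaternary (non-enolisable, as the photochemistry requires) and brings in the C10 oxygen; C10 is not yet a stereocentre because its two acyl arms are identical.

Step 11
Reactants: 13 hydroxy dione triol
Product: 14 2,10-O-(di-tert-butylsilylene) derivative of 13 (six-membered dioxasilinane spanning O-2 and O-10, spiro to the dione at C10; C4–OH free)
Conditions: tBu2Si(OTf)2 (1.1 equiv), 2,6-lutidine, CH2Cl2, 0 °C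
Reagents that add atoms: di-tert-butylsilyl bis(trifluoromethanesulfonate), CC(C)(C)[Si](OS(=O)(=O)C(F)(F)F)(OS(=O)(=O)C(F)(F)F)C(C)(C)C
Why: Silylene protection of a 1,3-diol: the C2 and C10 hydroxyls are cis on ring A and close a six-membered ring, the trans tertiary C4 hydroxyl cannot bridge; this ring later fixes C10 and holds one dione carbonyl next to C5.

Step 12
Reactants: 14 silylene-bridged 2,2-disubstituted cyclopentane-1,3-dione
Product: 17 trans-fused 4β-hydroxy-2α,10α-(di-tert-butylsilylenedioxy)-14-nordaucane-6,9-dione (5α-H), via cyclobutanol 15 (not isolated), via cis-fused diketone 16 (not isolated)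
Conditions: hν (300 nm), degassed MeCN, 15 °C; then DBU (0.3 equiv), 25 °C
Reagents that add atoms: none
Why: Proposed new method: n→π* excitation of the 1,3-dione lets the carbonyl that the silylene chair holds next to C5 abstract the C5 hydrogen cis to C10 through a six-membered transition state (C6=O···H–C5 across C10–C1), and the 1,4-biradical (C6/C5) collapses to cyclobutanol 15, which as a β-hydroxy ketone (C6–OH/C9=O across C10) opens by retro-aldol cleavage of C6–C10 with release of four-ring strain to give seven-membered ring B. The closest known reaction types are the Norrish–Yang photocyclization of 2,2-disubstituted 1,3-diketones with retro-aldol opening to 1,4-diketones, and the retro-aldol half of the de Mayo reaction. The only ring closed is the cyclobutanol (radical–radical combination of a 1,4-biradical, four-membered, cis-fused to ring A); ring B arises by fragmentation of that ring, not by a closure. C5 is first set cis by the four-ring geometry and is then equilibrated by DBU, as the carbon α to the C6 ketone, to the trans-fused epimer in which C6 is anti to the isopropyl group on C4 and can hydrogen-bond to the C4 hydroxyl; C10 is fixed on protonation of the C9 enol by the dioxasilinane ring, which together with ring B admits only the epimer with oxygen anti to the C1 methyl group. The step needs abstraction at C5 rather than at C2–H or the methyl group, and ring closure rather than α-cleavage or biradical fragmentation: the C2 hydrogen is anti to C10 and out of reach, the methyl hydrogens are primary, and the α-quaternary, α-oxygenated C10 is the substitution pattern that favours cyclization of the biradical.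

Step 13
Reactants: 17 trans-fused diketone
Product: 18 4β,6α-dihydroxy-2α,10α-(di-tert-butylsilylenedioxy)-14-nordaucan-9-one
Conditions: Me4NBH(OAc)3 (5 equiv), MeCN/AcOH 1:1, −30 to −10 °C
Reagents that add atoms: none
Why: Directed reduction of a β-hydroxy ketone (Evans–Saksena): the C4 hydroxyl binds boron and delivers hydride to C6 from its own β-face, giving the 6α-alcohol, while the C9 ketone, which has no free β-hydroxyl, is not reduced.

Step 14
Reactants: 18 hydroxy ketone; 19 angelic acid
Product: 20 6α-angeloyloxy-4β-hydroxy-2α,10α-(di-tert-butylsilylenedioxy)-14-nordaucan-9-one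
Conditions: 19 (3 equiv), 2,4,6-Cl3C6H2COCl (3 equiv), Et3N, toluene, 25 °C; then 18, toluene, 80 °C
Reagents that add atoms: none
Why: Yamaguchi esterification through the mixed 2,4,6-trichlorobenzoic anhydride without nucleophilic catalyst, conditions that acylate hindered secondary alcohols with angelic acid without Z-to-E isomerisation; the tertiary C4 hydroxyl does not react.

Step 15
Reactants: 20 angelate ketone
Product: 22 6α-angeloyloxy-4β-hydroxy-2α,10α-(di-tert-butylsilylenedioxy)dauc-8(14)-en-9-one, via Mannich base 21 (not isolated)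
Conditions: (CH2O)n (5 equiv), iPr2NH·CF3CO2H (1 equiv), CF3CO2H (10 mol %), THF, 65 °C
Reagents that add atoms: formaldehyde (as paraformaldehyde), C=O
Why: α-Methylenation of the ketone (Mannich condensation, then β-elimination of the amine) at C8, the only α-methylene group, since C10 is a methine inside the silylene ring; the new carbon is C14.

Step 16
Reactants: 22 α-methylene ketone
Product: 23 6α-angeloyloxy-2α,10α-(di-tert-butylsilylenedioxy)dauc-8(14)-ene-4β,9-diol (C9 epimers)
Conditions: NaBH4, CeCl3·7H2O, MeOH, −78 °C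
Reagents that add atoms: none
Why: Luche 1,2-reduction of the enone to the allylic alcohol; the configuration at C9 is irrelevant because C9 becomes sp2 in step 17.

Step 17
Reactants: 23 allylic alcohol
Product: 26 6α-angeloyloxy-2α,10α-(di-tert-butylsilylenedioxy)dauc-8-en-4β-ol, via allylic sulfonylhydrazine 24 (not isolated), via allylic diazene 25 (not isolated)
Conditions: 2-O2NC6H4SO2NHNH2, PPh3, EtO2CN=NCO2Et, N-methylmorpholine, −30 to 25 °C
Reagents that add atoms: none
Why: Reductive 1,3-transposition of the allylic alcohol: Mitsunobu displacement at C9 by the sulfonylhydrazide, loss of the sulfinic acid to the monoalkyl diazene and sigmatropic (retro-ene) loss of N2 deliver hydrogen to the exocyclic methylene and move the double bond to C8=C9, which creates the C8 methyl group.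

Step 18
Reactants: 26 silylene-protected alkene
Product: 27 6α-angeloyloxydauc-8-ene-2α,4β,10α-triol
Conditions: HF·pyridine, THF/pyridine, 0 °C to rt
Reagents that add atoms: none
Why: Fluoride cleavage of the Si–O bonds of the di-tert-butylsilylene acetal frees the C2 and C10 hydroxyls; the angelate, the trisubstituted alkene and the tertiary alcohol should be untouched.

Step 19
Reactants: 27 triol
Product: 28 6α-angeloyloxy-8α,9α-epoxydaucane-2α,4β,10α-triol
Conditions: VO(acac)2 (5 mol %), t-BuOOH (1.5 equiv), CH2Cl2, 0 °C to rt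
Reagents that add atoms: tert-butyl hydroperoxide, CC(C)(C)OO
Why: Hydroxyl-directed epoxidation of the cyclic allylic alcohol: oxygen is delivered syn to the 10α-hydroxyl, which sets C8 and C9 as the 8α,9α-epoxide, and the electron-poor angelate double bond does not react.

Step 20
Reactants: 28 epoxy triol
Product: 29 2α,10α-diacetoxy-6α-angeloyloxy-8α,9α-epoxydaucan-4β-ol (target)
Conditions: Ac2O, pyridine, DMAP (cat.), CH2Cl2, rt
Reagents that add atoms: acetic anhydride, CC(=O)OC(C)=O
Why: DMAP-catalysed acetylation of the two secondary hydroxyls (C2, C10); the tertiary C4 hydroxyl, flanked by the isopropyl group and the ring fusion, should not be acylated at room temperature.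

**Compound list**

1 | (S)-(+)-carvone | CC1=CC[C@H](C(C)=C)CC1=O | starting material
2 | (1S,5S)-cis-carveol | CC1=CC[C@H](C(C)=C)C[C@@H]1O | intermediate
3 | (1S,2S,4R,6R)-1-methyl-4-(prop-1-en-2-yl)-7-oxabicyclo[4.1.0]heptan-2-ol, all-cis | C[C@@]12O[C@@H]1C[C@H](C(C)=C)C[C@@H]2O | intermediate
4 | (1R,2S,4S,6R)-1-methyl-4-(prop-1-en-2-yl)-7-oxabicyclo[4.1.0]heptan-2-yl acetate | C[C@@]12O[C@@H]1C[C@H](C(C)=C)C[C@@H]2OC(C)=O | intermediate
5 | (1S,2R,4S)-2-formyl-2-methyl-4-(prop-1-en-2-yl)cyclopentyl acetate | O=C[C@@]1(C)[C@@H](OC(C)=O)C[C@@H](C(C)=C)C1 | intermediate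
6 | (1S,2R,4R)-2-formyl-4-hydroxy-2-methyl-4-(prop-1-en-2-yl)cyclopentyl acetate | O=C[C@@]1(C)[C@@H](OC(C)=O)C[C@@](O)(C(C)=C)C1 | intermediate
7 | (1S,2R,4R)-2-formyl-4-hydroxy-2-methyl-4-(propan-2-yl)cyclopentyl acetate | O=C[C@@]1(C)[C@@H](OC(C)=O)C[C@@](O)(C(C)C)C1 | intermediate
8 | (4-ethoxy-4-oxobutyl)triphenylphosphonium bromide | CCOC(=O)CCC[P+](c1ccccc1)(c1ccccc1)c1ccccc1.[Br-] | starting material
9 | ethyl (4Z)-5-[2α-acetoxy-4β-hydroxy-1β-methyl-4α-(propan-2-yl)cyclopent-1α-yl]pent-4-enoate | CCOC(=O)CC/C=C\[C@@]1(C)[C@@H](OC(C)=O)C[C@@](O)(C(C)C)C1 | intermediate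
10 | B-alkyl-9-borabicyclo[3.3.1]nonane from 9 (boron on C9) | CCOC(=O)CCC(B1C2CCCC1CCC2)C[C@@]1(C)[C@@H](OC(C)=O)C[C@@](O)(C(C)C)C1 | intermediate
11 | ethyl 4-oxo-5-[2α-acetoxy-4β-hydroxy-1β-methyl-4α-(propan-2-yl)cyclopent-1α-yl]pentanoate | CCOC(=O)CCC(=O)C[C@@]1(C)[C@@H](OC(C)=O)C[C@@](O)(C(C)C)C1 | intermediate
12 | 2-[2α,4β-dihydroxy-1β-methyl-4α-(propan-2-yl)cyclopent-1α-yl]cyclopentane-1,3-dione | O=C1CCC(=O)C1[C@@]1(C)[C@@H](O)C[C@@](O)(C(C)C)C1 | intermediate
13 | 2-hydroxy-2-[2α,4β-dihydroxy-1β-methyl-4α-(propan-2-yl)cyclopent-1α-yl]cyclopentane-1,3-dione | O=C1CCC(=O)C1(O)[C@@]1(C)[C@@H](O)C[C@@](O)(C(C)C)C1 | intermediate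
14 | 2,10-O-(di-tert-butylsilylene) derivative of 13 | O=C1CCC(=O)C12O[Si](C(C)(C)C)(C(C)(C)C)O[C@H]3C[C@@](O)(C(C)C)C[C@@]23C | intermediate
15 | cyclobutanol from 14 (C5–C6 bonded; four-ring C1–C5–C6–C10, cis-fused to ring A; C6–OH, C9=O) | O[C@@]12CCC(=O)[C@@]13O[Si](C(C)(C)C)(C(C)(C)C)O[C@H]4C[C@@](O)(C(C)C)[C@@H]2[C@@]34C | intermediate
16 | cis-fused (5β-H) 4β-hydroxy-2α,10α-(di-tert-butylsilylenedioxy)-14-nordaucane-6,9-dione | O=C1CCC(=O)[C@H]2O[Si](C(C)(C)C)(C(C)(C)C)O[C@H]3C[C@@](O)(C(C)C)[C@@H]1[C@@]23C | intermediate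
17 | trans-fused (5α-H) 4β-hydroxy-2α,10α-(di-tert-butylsilylenedioxy)-14-nordaucane-6,9-dione | O=C1CCC(=O)[C@H]2O[Si](C(C)(C)C)(C(C)(C)C)O[C@H]3C[C@@](O)(C(C)C)[C@H]1[C@@]23C | intermediate
18 | 4β,6α-dihydroxy-2α,10α-(di-tert-butylsilylenedioxy)-14-nordaucan-9-one | O[C@H]1CCC(=O)[C@H]2O[Si](C(C)(C)C)(C(C)(C)C)O[C@H]3C[C@@](O)(C(C)C)[C@H]1[C@@]23C | intermediate
19 | angelic acid, (Z)-2-methylbut-2-enoic acid | C/C=C(/C)C(=O)O | starting material
20 | 6α-angeloyloxy-4β-hydroxy-2α,10α-(di-tert-butylsilylenedioxy)-14-nordaucan-9-one | C/C=C(/C)C(=O)O[C@H]1CCC(=O)[C@H]2O[Si](C(C)(C)C)(C(C)(C)C)O[C@H]3C[C@@](O)(C(C)C)[C@H]1[C@@]23C | intermediate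
21 | Mannich base of 20 (8-(diisopropylaminomethyl) ketone; C8 epimers) | C/C=C(/C)C(=O)O[C@H]1CC(CN(C(C)C)C(C)C)C(=O)[C@H]2O[Si](C(C)(C)C)(C(C)(C)C)O[C@H]3C[C@@](O)(C(C)C)[C@H]1[C@@]23C | intermediate
22 | 6α-angeloyloxy-4β-hydroxy-2α,10α-(di-tert-butylsilylenedioxy)dauc-8(14)-en-9-one | C/C=C(/C)C(=O)O[C@H]1CC(=C)C(=O)[C@H]2O[Si](C(C)(C)C)(C(C)(C)C)O[C@H]3C[C@@](O)(C(C)C)[C@H]1[C@@]23C | intermediate
23 | 6α-angeloyloxy-2α,10α-(di-tert-butylsilylenedioxy)dauc-8(14)-ene-4β,9-diol (C9 epimers) | C/C=C(/C)C(=O)O[C@H]1CC(=C)C(O)[C@H]2O[Si](C(C)(C)C)(C(C)(C)C)O[C@H]3C[C@@](O)(C(C)C)[C@H]1[C@@]23C | intermediate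
24 | N-(C9-allyl)-N-(2-nitrophenylsulfonyl)hydrazine from 23 | C/C=C(/C)C(=O)O[C@H]1CC(=C)C(N(N)S(=O)(=O)c4ccccc4[N+](=O)[O-])[C@H]2O[Si](C(C)(C)C)(C(C)(C)C)O[C@H]3C[C@@](O)(C(C)C)[C@H]1[C@@]23C | intermediate
25 | C9 monoalkyl diazene from 24 | C/C=C(/C)C(=O)O[C@H]1CC(=C)C(N=N)[C@H]2O[Si](C(C)(C)C)(C(C)(C)C)O[C@H]3C[C@@](O)(C(C)C)[C@H]1[C@@]23C | intermediate
26 | 6α-angeloyloxy-2α,10α-(di-tert-butylsilylenedioxy)dauc-8-en-4β-ol | C/C=C(/C)C(=O)O[C@H]1CC(C)=C[C@H]2O[Si](C(C)(C)C)(C(C)(C)C)O[C@H]3C[C@@](O)(C(C)C)[C@H]1[C@@]23C | intermediate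
27 | 6α-angeloyloxydauc-8-ene-2α,4β,10α-triol | C/C=C(/C)C(=O)O[C@H]1CC(C)=C[C@@H](O)[C@@]2(C)[C@@H](O)C[C@@](O)(C(C)C)[C@H]12 | intermediate
28 | 6α-angeloyloxy-8α,9α-epoxydaucane-2α,4β,10α-triol | C/C=C(/C)C(=O)O[C@H]1C[C@@]2(C)O[C@H]2[C@@H](O)[C@@]2(C)[C@@H](O)C[C@@](O)(C(C)C)[C@H]12 | intermediate
29 | 2α,10α-diacetoxy-6α-angeloyloxy-8α,9α-epoxydaucan-4β-ol | C/C=C(/C)C(=O)O[C@H]1C[C@@]2(C)O[C@H]2[C@@H](OC(C)=O)[C@@]2(C)[C@@H](OC(C)=O)C[C@@](O)(C(C)C)[C@H]12 | target

Total step count: 20. Longest linear sequence: 20 steps (1 to 29).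

**Steps most likely to fail**

Step 12. The excited dione may undergo α-cleavage towards the oxygen-substituted C10 radical, the 1,4-biradical may fragment into a cyclopentene and an enol instead of closing, or hydrogen may be taken from the C1 methyl group. The fallback uses known chemistry and separates the C–H abstraction from the fragmentation on a single carbonyl chromophore. It sets out from 14. One equivalent of NaBH4 (MeOH/CH2Cl2, −78 °C) reduces one dione carbonyl and gives the hydroxy ketone F1, in which the carbonyl next to C5 is kept; the regioisomeric mono-alcohol is returned to 14 by Dess–Martin oxidation. Irradiation of F1 at 300 nm is then the Norrish–Yang cyclization of a simple α-alkoxy, α-quaternary ketone and gives the cyclobutanediol F2, which is isolated. Dess–Martin oxidation of the secondary hydroxyl of F2 gives the β-hydroxy ketone 15, which DBU opens and equilibrates through 16. The fallback comes back to the route at 17.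

Step 5. The [2,3]-shift may deliver oxygen to the wrong face of C4, oxidation may occur at the isopropenyl methyl group instead of the ring methine, or the aldehyde may be over-oxidised.

Step 17. The Mitsunobu displacement at the hindered C9 carbinol may be slow, or the hydrazide may attack the methylene terminus (SN2′), which would return the exocyclic alkene. The fallback reaches the same alkene through a hydrazone. It sets out from 22. RhCl3·3H2O (5 mol %), EtOH, 70 °C isomerises the exocyclic enone to the endocyclic 8-methyl enone F3. TsNHNH2 (EtOH, 50 °C) gives the tosylhydrazone F4. Catecholborane (CHCl3, 0 °C), then NaOAc·3H2O (60 °C), reduces the C=N bond, and loss of sulfinate and N2 from the resulting diazene puts hydrogen on C7 and the double bond at C8=C9. The fallback comes back to the route at 26.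

**Further compounds**

F1 | step 12 | mono-alcohol of 14 (C9–OH, C6=O next to C5; C9 epimers) | O=C1CCC(O)[C@@]12O[Si](C(C)(C)C)(C(C)(C)C)O[C@H]3C[C@@](O)(C(C)C)C[C@@]23C
F2 | step 12 | cyclobutanediol (C5–C6 bonded; C6–OH and C9–OH) | O[C@@]12CCC(O)[C@@]13O[Si](C(C)(C)C)(C(C)(C)C)O[C@H]4C[C@@](O)(C(C)C)[C@@H]2[C@@]34C
F3 | step 17 | 6α-angeloyloxy-4β-hydroxy-2α,10α-(di-tert-butylsilylenedioxy)dauc-7-en-9-one | C/C=C(/C)C(=O)O[C@H]1C=C(C)C(=O)[C@H]2O[Si](C(C)(C)C)(C(C)(C)C)O[C@H]3C[C@@](O)(C(C)C)[C@H]1[C@@]23C
F4 | step 17 | tosylhydrazone of F3 | C/C=C(/C)C(=O)O[C@H]1C=C(C)C(=NNS(=O)(=O)c4ccc(C)cc4)[C@H]2O[Si](C(C)(C)C)(C(C)(C)C)O[C@H]3C[C@@](O)(C(C)C)[C@H]1[C@@]23C
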